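**Retrosynthetic overview**
1. 27 ⇐ ester/silyl ether cleavage ⇐ cross-metathesis (C14=C15 terminus) ⇐ Wittig methylenation of a C3 ketone ⇐ conjugate reduction of a cross-conjugated dienone (C4=C5 and a C1=C2 arylidene), which sets C2.
2. Ring B (C6–C11 bond) ⇐ one-flask soft enolisation / bromonium formation from a (10R,11S)-10-bromo-11-acetoxy unit / capture at C11 by C6 / re-enolisation / α-face protonation of C6.
3. Bromo acetate ⇐ Shi epoxide of the E-C10=C11 olefin; dienone ⇐ IBX; C7 and the arene ⇐ copper-catalysed asymmetric conjugate addition to 3-methylcyclohex-2-enone with aldol capture of the aryl aldehyde.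
4. Ring order: arene (purchased), ring A (C2–C7, purchased as 3-methylcyclohex-2-enone), ring B (C6–C11) last.
5. Enabling feature: C6 of ring A is the γ-carbon (vinylogous α-position) of a C3 carbonyl, the carbon that ends as the exocyclic methylene carbon, and C10(Br)–C11(quaternary) of ring B is the anti-opened bromonium ion of an E olefin; the C1=C2 arylidene removes every other enolisable hydrogen of ring A.

Key step: step 11

Remark on the chemistry: locants follow the diterpenoid chain (C1 benzylic carbon; ring A = C2–C7 with C3 bearing the exocyclic methylene and C7 the angular methyl; ring B = C6–C11 with Br on C10; C12–C15 side chain; target = 2R,6S,7S,10R,11R), Ar = 3-bromo-5-(methoxycarbonyl)-2-(triisopropylsilyloxy)phenyl, the arylidene geometry (drawn Z) is of no consequence, and hex-1-en-5-yne and the L-fructose-derived enantiomer of the Shi ketone are assumed to be purchasable.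

**Step 1**
Reactants: 1 methyl 3-formyl-4-hydroxybenzoate
Product: 2 methyl 3-bromo-5-formyl-4-hydroxybenzoate
Conditions: Br2, NaOAc, AcOH, rt
Reagents that add atoms: bromine, BrBr
Why: Electrophilic aromatic bromination goes to the free ortho position of the phenol because the para position carries the ester.

**Step 2**
Reactants: 2 methyl 3-bromo-5-formyl-4-hydroxybenzoate
Product: 3 methyl 3-bromo-5-formyl-4-(triisopropylsilyloxy)benzoate
Conditions: TIPSCl, imidazole, DMF, rt
Reagents that add atoms: triisopropylsilyl chloride, CC(C)[Si](Cl)(C(C)C)C(C)C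
Why: Silyl ether formation masks the acidic phenol against the organometallic and Lewis-acidic steps that follow.

**Step 3**
Reactants: 4 hex-1-en-5-yne; 5 oxirane
Product: 8 (E)-4-methylocta-3,7-dien-1-ol, via alkenylalane 6 (not isolated), via lithium alanate 7 (not isolated)
Conditions: Me3Al, Cp2ZrCl2 (20 mol %), CH2Cl2, 0 °C → rt; then n-BuLi, hexane/THF, −30 °C; then 5, −30 °C → rt; aq. HCl
Reagents that add atoms: trimethylaluminium, C[Al](C)C
Why: Negishi zirconium-catalysed carboalumination adds methyl and aluminium syn across the terminal alkyne (methyl to the internal carbon) and the derived alanate opens oxirane with retention at the alkenyl carbon, so the C10=C11 olefin should form as the E isomer only.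

**Step 4**
Reactants: 8 (E)-4-methylocta-3,7-dien-1-ol
Product: 9 (E)-1-bromo-4-methylocta-3,7-diene
Conditions: CBr4, PPh3, CH2Cl2, 0 °C
Reagents that add atoms: carbon tetrabromide, BrC(Br)(Br)Br
Why: The Appel reaction converts the primary alcohol into the bromide under neutral conditions that leave both olefins untouched.

**Step 5**
Reactants: 9 (E)-1-bromo-4-methylocta-3,7-diene; 10 3-methylcyclohex-2-en-1-one; 3 methyl 3-bromo-5-formyl-4-(triisopropylsilyloxy)benzoate
Product: 13 (3S)-2-[Ar(hydroxy)methyl]-3-methyl-3-[(E)-4-methylocta-3,7-dien-1-yl]cyclohexan-1-one (aldol adduct), via Grignard reagent 11 (not isolated), via magnesium enolate 12 (not isolated)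
Conditions: Mg, THF, rt; then 10, Cu(OTf)2 (3 mol %), chiral imidazolinium (N-heterocyclic carbene) ligand (4 mol %), Et2O, −30 °C; then 3, THF, −78 → −20 °C; aq. NH4Cl
Reagents that add atoms: none
Why: Copper-catalysed asymmetric conjugate addition of the Grignard reagent to the β-methyl enone creates the quaternary C7 (face chosen by the ligand enantiomer) and the regiodefined magnesium enolate is trapped at C2 by aldol addition; the two further centres (a diastereomer mixture) are removed in step 6.

**Step 6**
Reactants: 13 aldol adduct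
Product: 15 (3S)-2-[(Z)-Ar-methylidene]-3-methyl-3-[(E)-4-methylocta-3,7-dien-1-yl]cyclohexan-1-one, via mesylate 14 (not isolated)
Conditions: MsCl, Et3N, CH2Cl2, 0 °C; then DBU, rt
Reagents that add atoms: none
Why: Mesylation followed by E1cB elimination gives the α-arylidene ketone, which carries the arene and leaves C2 without hydrogen.

**Step 7**
Reactants: 15 arylidene ketone
Product: 16 (5R)-6-[(Z)-Ar-methylidene]-5-methyl-5-[(E)-4-methylocta-3,7-dien-1-yl]cyclohex-2-en-1-one
Conditions: IBX, DMSO/fluorobenzene, 70 °C
Reagents that add atoms: none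
Why: IBX-mediated dehydrogenation of the ketone to the enone can only occur across C4–C5, because C7 is quaternary and C2 is already sp2.

**Step 8**
Reactants: 16 cross-conjugated dienone
Product: 17 (5R)-6-[(Z)-Ar-methylidene]-5-{2-[(2S,3S)-3-(but-3-en-1-yl)-3-methyloxiran-2-yl]ethyl}-5-methylcyclohex-2-en-1-one
Conditions: ent-Shi ketone (30 mol %), KHSO5 (as Oxone), K2CO3, Bu4NHSO4, MeCN/CH2(OMe)2/aq. Na2B4O7 buffer, 0 °C
Reagents that add atoms: potassium peroxymonosulfate, [K+].[O-]S(=O)(=O)OO
Why: Shi epoxidation by the chiral dioxirane should select the electron-rich E-trisubstituted C10=C11 olefin over the two electron-poor enone double bonds and the monosubstituted vinyl group, and the catalyst, not the remote C7, sets the 10S,11S epoxide.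

**Step 9**
Reactants: 17 epoxide
Product: 18 (5R)-6-[(Z)-Ar-methylidene]-5-[(3R,4S)-3-bromo-4-hydroxy-4-methyloct-7-en-1-yl]-5-methylcyclohex-2-en-1-one
Conditions: Li2NiBr4, THF, 0 °C → rt; pH 7 phosphate buffer
Reagents that add atoms: dilithium tetrabromonickelate, [Li+].[Li+].Br[Ni-2](Br)(Br)Br
Why: Halohydrin formation by SN2 opening of the epoxide with soft bromide at the less substituted C10 proceeds with inversion and gives the anti bromohydrin (10R,11S), bromine on the secondary and oxygen on the tertiary carbon.

**Step 10**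
Reactants: 18 bromohydrin
Product: 19 tertiary acetate of 18 [(3R,4S)-4-acetoxy-3-bromo-4-methyloct-7-en-1-yl side chain]
Conditions: Ac2O, DMAP, Et3N, CH2Cl2, rt
Reagents that add atoms: acetic anhydride, CC(=O)OC(C)=O
Why: DMAP-catalysed acylation esterifies the tertiary alcohol without forming the alkoxide that would close back to the epoxide.

**Step 11**
Reactants: 19 bromo acetate
Product: 22 trans-fused bicyclic dienone (ring B closed), via silyl trienol ether 20 (not isolated), via bicyclic silyl trienol ether 21 (not isolated)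
Conditions: TBSOTf (4 equiv), Et3N (6 equiv), CH2Cl2, −78 °C → rt; then 1 M HCl, THF, 0 °C
Reagents that add atoms: none
Why: Proposed new method: TBSOTf/Et3N first soft-enolises 19, whose only enolisable hydrogens sit on C6, to the silyl trienol ether 20, and excess TBSOTf then ionises the tertiary C11 acetate (as silyl triflates ionise tert-alkyl esters) with anchimeric assistance of the anti C10–Br bond, giving a configurationally defined bromonium ion across C10–C11; the closest known reaction types are the bromonium-initiated cation–olefin (polyene) cyclisation, the stereospecific generation of bromonium ions from enantiopure bromohydrin esters and the Lewis-acid γ-alkylation of silyl dienol ethers by SN1 electrophiles. The γ-carbon C6 of the dienol ether opens the bromonium ion at its tertiary carbon C11 anti to bromine in a 6-endo closure (both former olefin carbons end inside ring B), the only six-membered mode open to the tether on C7. C10 keeps the R configuration of 19 and C11 becomes R by double inversion (bromine displaces acetate, C6 displaces bromine), so the E geometry of the original olefin and the Shi epoxidation together place bromine equatorial and the C11 methyl axial. Because C6 is an endocyclic sp2 carbon next to the tether-bearing C7, the C–C bond is expected to form with a cis ring fusion under kinetic control, which is why the sequence continues in the same flask: Et3N re-enolises the ring-closed silyloxocarbenium ion at C6–H (again the only acidic hydrogen, C2 being blocked by the arylidene) to the bicyclic trienol ether 21, in which C6 is planar. The acid quench should protonate 21 at the γ-carbon C6 from the α face, opposite the syn-axial methyl groups on C7 and C11 that flank the β face, and this sets the trans ring fusion (6S). The step needs γ- rather than α-reactivity of the dienol ether (secured by the silyl, not metal, dienolate and by ring size), Markovnikov opening at C11 (tertiary versus secondary carbon) and a silent vinyl terminus (monosubstituted, far less nucleophilic than the dienol ether).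

**Step 12**
Reactants: 22 trans-fused bicyclic dienone
Product: 24 saturated C3 ketone with equatorial arylmethyl group at C2, via C2-epimeric ketone 23 (not isolated)
Conditions: [(Ph3P)CuH]6 (0.5 equiv), H2O (10 equiv), toluene, rt; then DBU (0.2 equiv), CH2Cl2, rt
Reagents that add atoms: none
Why: Copper hydride conjugate reduction should saturate both enone double bonds while bromides and isolated olefins stay untouched, and base equilibration of the enolisable C2 places the arylmethyl group equatorial (2S), the thermodynamic position on the trans-decalone.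

**Step 13**
Reactants: 24 saturated ketone
Product: 25 exocyclic methylene compound (C3=CH2)
Conditions: Ph3PCH3Br, KN(SiMe3)2, THF, 0 °C; then 24, 0 → 50 °C
Reagents that add atoms: methyltriphenylphosphonium bromide, [Br-].C[P+](c1ccccc1)(c1ccccc1)c1ccccc1
Why: Wittig methylenation of the C3 ketone; epimerisation at C2 by the basic ylide can only return the same equatorial isomer.

**Step 14**
Reactants: 25 exocyclic methylene compound
Product: 26 callophycoic acid H methyl ester triisopropylsilyl ether
Conditions: second-generation Grubbs catalyst (5 mol %), 2-methylbut-2-ene/CH2Cl2, 40 °C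
Reagents that add atoms: 2-methylbut-2-ene, CC=C(C)C
Why: Olefin cross-metathesis of the monosubstituted vinyl group with 2-methylbut-2-ene builds the trisubstituted terminus, the hindered 1,1-disubstituted exocyclic methylene being expected to stay inert toward the ruthenium carbene.

**Step 15**
Reactants: 26 protected callophycoic acid H
Product: 27 callophycoic acid H
Conditions: LiOH, THF/MeOH/H2O, 45 °C; then 1 M HCl to pH 3
Reagents that add atoms: lithium hydroxide, [Li+].[OH-]
Why: Saponification of the methyl ester together with basic cleavage of the aryl silyl ether; the equatorial secondary bromide next to a quaternary carbon has no anti-periplanar hydrogen in the chair and is hindered toward substitution.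

**Compound list**
1 | methyl 3-formyl-4-hydroxybenzoate | O=Cc1cc(C(=O)OC)ccc1O | starting material
2 | methyl 3-bromo-5-formyl-4-hydroxybenzoate | O=Cc1cc(C(=O)OC)cc(Br)c1O | intermediate
3 | methyl 3-bromo-5-formyl-4-(triisopropylsilyloxy)benzoate (ArCHO) | O=Cc1cc(C(=O)OC)cc(Br)c1O[Si](C(C)C)(C(C)C)C(C)C | intermediate
4 | hex-1-en-5-yne | C#CCCC=C | starting material
5 | oxirane | C1CO1 | starting material
6 | dimethyl[(E)-2-methylhexa-1,5-dien-1-yl]alane | C[Al](C)/C=C(\C)CCC=C | intermediate
7 | lithium butyldimethyl[(E)-2-methylhexa-1,5-dien-1-yl]alanate | [Li+].CCCC[Al-](C)(C)/C=C(\C)CCC=C | intermediate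
8 | (E)-4-methylocta-3,7-dien-1-ol | OCC/C=C(\C)CCC=C | intermediate
9 | (E)-1-bromo-4-methylocta-3,7-diene | BrCC/C=C(\C)CCC=C | intermediate
10 | 3-methylcyclohex-2-en-1-one | CC1=CC(=O)CCC1 | starting material
11 | [(E)-4-methylocta-3,7-dien-1-yl]magnesium bromide | Br[Mg]CC/C=C(\C)CCC=C | intermediate
12 | bromomagnesium (S)-3-methyl-3-[(E)-4-methylocta-3,7-dien-1-yl]cyclohex-1-en-1-olate | Br[Mg]OC1=C[C@](C)(CC/C=C(\C)CCC=C)CCC1 | intermediate
13 | (3S)-2-[Ar(hydroxy)methyl]-3-methyl-3-[(E)-4-methylocta-3,7-dien-1-yl]cyclohexan-1-one (aldol adduct; diastereomer mixture at C2 and the carbinol carbon) | O=C1CCC[C@@](C)(CC/C=C(\C)CCC=C)C1C(O)c1cc(C(=O)OC)cc(Br)c1O[Si](C(C)C)(C(C)C)C(C)C | intermediate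
14 | methanesulfonate of 13 | O=C1CCC[C@@](C)(CC/C=C(\C)CCC=C)C1C(OS(C)(=O)=O)c1cc(C(=O)OC)cc(Br)c1O[Si](C(C)C)(C(C)C)C(C)C | intermediate
15 | (3S)-2-[(Z)-Ar-methylidene]-3-methyl-3-[(E)-4-methylocta-3,7-dien-1-yl]cyclohexan-1-one | O=C1CCC[C@@](C)(CC/C=C(\C)CCC=C)/C1=C/c1cc(C(=O)OC)cc(Br)c1O[Si](C(C)C)(C(C)C)C(C)C | intermediate
16 | (5R)-6-[(Z)-Ar-methylidene]-5-methyl-5-[(E)-4-methylocta-3,7-dien-1-yl]cyclohex-2-en-1-one | O=C1C=CC[C@@](C)(CC/C=C(\C)CCC=C)/C1=C/c1cc(C(=O)OC)cc(Br)c1O[Si](C(C)C)(C(C)C)C(C)C | intermediate
17 | (5R)-6-[(Z)-Ar-methylidene]-5-{2-[(2S,3S)-3-(but-3-en-1-yl)-3-methyloxiran-2-yl]ethyl}-5-methylcyclohex-2-en-1-one | O=C1C=CC[C@@](C)(CC[C@@H]2O[C@@]2(C)CCC=C)/C1=C/c1cc(C(=O)OC)cc(Br)c1O[Si](C(C)C)(C(C)C)C(C)C | intermediate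
18 | (5R)-6-[(Z)-Ar-methylidene]-5-[(3R,4S)-3-bromo-4-hydroxy-4-methyloct-7-en-1-yl]-5-methylcyclohex-2-en-1-one | O=C1C=CC[C@@](C)(CC[C@@H](Br)[C@@](C)(O)CCC=C)/C1=C/c1cc(C(=O)OC)cc(Br)c1O[Si](C(C)C)(C(C)C)C(C)C | intermediate
19 | tertiary acetate of 18, side chain (3R,4S)-4-acetoxy-3-bromo-4-methyloct-7-en-1-yl | O=C1C=CC[C@@](C)(CC[C@@H](Br)[C@@](C)(OC(C)=O)CCC=C)/C1=C/c1cc(C(=O)OC)cc(Br)c1O[Si](C(C)C)(C(C)C)C(C)C | intermediate
20 | tert-butyldimethylsilyl trienol ether of 19 (1-silyloxycyclohexa-1,3-diene with C6 as diene terminus, Z arylidene kept) | CC(C)(C)[Si](C)(C)OC1=CC=C[C@@](C)(CC[C@@H](Br)[C@@](C)(OC(C)=O)CCC=C)/C1=C/c1cc(C(=O)OC)cc(Br)c1O[Si](C(C)C)(C(C)C)C(C)C | intermediate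
21 | bicyclic silyl trienol ether (ring B closed, C6 sp2, C7, C10 and C11 arranged as in 27) | CC(C)(C)[Si](C)(C)OC1=CC=C2[C@@](C)(CCC=C)[C@H](Br)CC[C@@]2(C)/C1=C/c1cc(C(=O)OC)cc(Br)c1O[Si](C(C)C)(C(C)C)C(C)C | intermediate
22 | trans-fused bicyclic dienone (3-oxo, C4=C5, Z C1=C2 arylidene, C6–H α, Br equatorial, C7, C10 and C11 as in 27) | O=C1C=C[C@@H]2[C@@](C)(CCC=C)[C@H](Br)CC[C@@]2(C)/C1=C/c1cc(C(=O)OC)cc(Br)c1O[Si](C(C)C)(C(C)C)C(C)C | intermediate
23 | saturated C3 ketone, C2 epimer (arylmethyl axial, α) | O=C1CC[C@@H]2[C@@](C)(CCC=C)[C@H](Br)CC[C@@]2(C)[C@H]1Cc1cc(C(=O)OC)cc(Br)c1O[Si](C(C)C)(C(C)C)C(C)C | intermediate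
24 | saturated C3 ketone, arylmethyl equatorial (β), all stereocentres as in 27 | O=C1CC[C@@H]2[C@@](C)(CCC=C)[C@H](Br)CC[C@@]2(C)[C@@H]1Cc1cc(C(=O)OC)cc(Br)c1O[Si](C(C)C)(C(C)C)C(C)C | intermediate
25 | exocyclic methylene compound (C3=CH2, but-3-enyl side chain) | C=C1CC[C@@H]2[C@@](C)(CCC=C)[C@H](Br)CC[C@@]2(C)[C@@H]1Cc1cc(C(=O)OC)cc(Br)c1O[Si](C(C)C)(C(C)C)C(C)C | intermediate
26 | callophycoic acid H methyl ester triisopropylsilyl ether | C=C1CC[C@@H]2[C@@](C)(CCC=C(C)C)[C@H](Br)CC[C@@]2(C)[C@@H]1Cc1cc(C(=O)OC)cc(Br)c1O[Si](C(C)C)(C(C)C)C(C)C | intermediate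
27 | callophycoic acid H (2R,6S,7S,10R,11R in the locants used here) | C=C1CC[C@@H]2[C@@](C)(CCC=C(C)C)[C@H](Br)CC[C@@]2(C)[C@@H]1Cc1cc(C(=O)O)cc(Br)c1O | target

**Totals**
Total step count: 15. Longest linear sequence: 13 steps (steps 3–15, from hex-1-en-5-yne).

**Steps most likely to fail**

Step 11 (Proposed new method). What may go wrong: the tertiary cation may lose a proton before C6 attacks, or the congested C6–H may not be removed again under the silylating conditions, so that the cis ring fusion formed under kinetic control survives the quench. The fallback separates the events into operations of known type and sets out from 19. Silylation at −78 °C only (TBSOTf, Et3N, short contact) should allow the silyl trienol ether 20 to be isolated. A Lewis-acid SN1 alkylation of the silyl dienol ether at its γ-carbon by the tertiary ester (Me2AlCl or ZnBr2, CH2Cl2, −78 °C, aqueous work-up) should then give the cis-fused bicyclic dienone F1. The ring fusion is then inverted by classical deconjugation–reconjugation of an enone: KN(SiMe3)2, THF, −78 °C gives the potassium dienolate F2, a kinetic quench with AcOH gives the β,γ-unsaturated ketone F3, and catalytic HCl in THF reprotonates C6 from the α face. The route is rejoined at 22.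

Step 9. What may go wrong: poor regiocontrol in the opening of the trisubstituted epoxide (bromide attack at the tertiary carbon) or Lewis-acid-induced rearrangement of the epoxide to a ketone. The fallback sets out from 16 and replaces steps 8–10. Bromoacetoxylation with NBS in AcOH/NaOAc at 0 °C (bromonium ion opened anti by acetic acid at the tertiary carbon) should give 19 together with its (10S,11R) diastereomer F4. The two are separated by chromatography and the route is rejoined at 19, at the price of the reagent control of the epoxidation.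

Step 5. What may go wrong: aldol capture at the enolate carbon next to the new quaternary centre may be slow, so that proton transfer or retro-aldol cleavage takes over and surplus Grignard reagent consumes the aldehyde. The fallback sets out from 9 and 10 and replaces steps 5–7. The conjugate addition is run alone and quenched with NH4Cl to give (S)-3-methyl-3-[(E)-4-methylocta-3,7-dien-1-yl]cyclohexan-1-one F5. IBX dehydrogenation gives (R)-5-methyl-5-[(E)-4-methylocta-3,7-dien-1-yl]cyclohex-2-en-1-one F6. Kinetic deprotonation with LiN(iPr)2 at −78 °C gives the lithium α′-enolate F7, aldol addition to 3 gives the α′-aldol adduct F8, and mesylation to the mesylate F9 followed by DBU elimination rejoins the route at 16.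

**Further compounds**
F1 | step 11 | cis-fused bicyclic dienone (C6 epimer of 22) | O=C1C=C[C@H]2[C@@](C)(CCC=C)[C@H](Br)CC[C@@]2(C)/C1=C/c1cc(C(=O)OC)cc(Br)c1O[Si](C(C)C)(C(C)C)C(C)C
F2 | step 11 | potassium dienolate of F1 | [K+].[O-]C1=CC=C2[C@@](C)(CCC=C)[C@H](Br)CC[C@@]2(C)/C1=C/c1cc(C(=O)OC)cc(Br)c1O[Si](C(C)C)(C(C)C)C(C)C
F3 | step 11 | β,γ-unsaturated ketone (C5=C6, C4 methylene) | O=C1CC=C2[C@@](C)(CCC=C)[C@H](Br)CC[C@@]2(C)/C1=C/c1cc(C(=O)OC)cc(Br)c1O[Si](C(C)C)(C(C)C)C(C)C
F4 | step 9 | (10S,11R) diastereomer of 19 | O=C1C=CC[C@@](C)(CC[C@H](Br)[C@](C)(OC(C)=O)CCC=C)/C1=C/c1cc(C(=O)OC)cc(Br)c1O[Si](C(C)C)(C(C)C)C(C)C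
F5 | step 5 | (S)-3-methyl-3-[(E)-4-methylocta-3,7-dien-1-yl]cyclohexan-1-one | O=C1CCC[C@@](C)(CC/C=C(\C)CCC=C)C1
F6 | step 5 | (R)-5-methyl-5-[(E)-4-methylocta-3,7-dien-1-yl]cyclohex-2-en-1-one | O=C1C=CC[C@@](C)(CC/C=C(\C)CCC=C)C1
F7 | step 5 | lithium α′-enolate of F6 | [Li+].[O-]C1=C[C@](C)(CC/C=C(\C)CCC=C)CC=C1
F8 | step 5 | α′-aldol adduct of F6 with 3 | O=C1C=CC[C@@](C)(CC/C=C(\C)CCC=C)C1C(O)c1cc(C(=O)OC)cc(Br)c1O[Si](C(C)C)(C(C)C)C(C)C
F9 | step 5 | methanesulfonate of F8 | O=C1C=CC[C@@](C)(CC/C=C(\C)CCC=C)C1C(OS(C)(=O)=O)c1cc(C(=O)OC)cc(Br)c1O[Si](C(C)C)(C(C)C)C(C)C
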